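**Retrosynthetic overview**

- Feature: in the six-membered ring (C1 quaternary carbinol carrying C7, C2 ketone, C3=C4, C5 carbinol, C6 benzoate) the C2 and C5 oxygens sit 1,4 to each other across the C3=C4 alkene, the footprint of O2 added across a C2=C3–C4=C5 diene.
- Target ⇐ C5-silylated enone ⇐ cis-2,5-diol ⇐ 2,5-epidioxide (2,3-dioxabicyclo[2.2.2]octene) by O–O reduction and steric differentiation of the two allylic alcohols.
- Key disconnection: both C–O bonds of the peroxide bridge ⇒ singlet oxygen + trans-(1R,6S)-diene dibenzoate, the face being relayed from C1 and C6.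
- Diene ⇐ C3=C4 alkene (Br2, then loss of 2 HBr) ⇐ Sharpless epoxide of (cyclohexa-1,4-dienyl)methanol opened at C6 by benzoate ⇐ buta-1,3-diene + methyl propiolate.
- Ring order: carbocycle (step 1), oxirane (step 3, opened in step 4), peroxide bicycle (step 8, opened in step 9).

Key step: step 8

**Remarks**

- Locants: the ring carbons keep the target numbering (C1 quaternary carbinol, C2, C3, C4, C5, C6 benzoate carbon, C7 exocyclic CH2) in every intermediate from 8 onward, and descriptors are quoted with these locants.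
- Assumption: L-(+)-tartrate esters give the (S,S)-epoxide from 1-cyclohexenylmethanols, so the D-(−) ester is taken for the (1R,6R)-epoxide 5.
- Compounds 9 and 10 are drawn as one of the two possible anti-addition diastereomers at C3/C4; the other converges on the same diene 11.

**Route**

Step 1
Reactants: 1 buta-1,3-diene; 2 methyl propiolate
Product: 3 methyl cyclohexa-1,4-diene-1-carboxylate
Conditions: toluene, hydroquinone (cat.), sealed vessel, 110 °C
Reagents that add atoms: none
Why: Thermal [4+2] Diels–Alder cycloaddition of the diene to the acetylenic ester gives the skipped 1,4-diene with the ester on the new trisubstituted alkene; no stereocentre is formed.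

Step 2
Reactants: 3 methyl cyclohexa-1,4-diene-1-carboxylate
Product: 4 (cyclohexa-1,4-dien-1-yl)methanol
Conditions: DIBAL-H (2.5 equiv), CH2Cl2, −78 → 0 °C; Rochelle salt work-up
Reagents that add atoms: none
Why: Hydride 1,2-reduction of the conjugated ester by DIBAL-H should stop at the allylic alcohol and leave both alkenes untouched.

Step 3
Reactants: 4 (cyclohexa-1,4-dien-1-yl)methanol
Product: 5 [(1R,6R)-7-oxabicyclo[4.1.0]hept-3-en-1-yl]methanol
Conditions: Ti(OiPr)4 (10 mol%), D-(−)-diethyl tartrate (12 mol%), TBHP, 4 Å MS, CH2Cl2, −20 °C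
Reagents that add atoms: tert-butyl hydroperoxide, CC(C)(C)OO
Why: Katsuki–Sharpless asymmetric epoxidation acts only on the allylic C1=C6 alkene, the titanium–tartrate complex delivering oxygen to one enantioface so that C1 and C6 are set together as 1R,6R, while the isolated C3=C4 alkene is inert to Ti/TBHP.

Step 4
Reactants: 5 [(1R,6R)-7-oxabicyclo[4.1.0]hept-3-en-1-yl]methanol; 6 benzoic acid
Product: 7 (1S,6R)-6-hydroxy-6-(hydroxymethyl)cyclohex-3-en-1-yl benzoate
Conditions: Ti(OiPr)4 (1.5 equiv), PhCO2H (1.2 equiv), CH2Cl2, rt; aq. tartaric acid work-up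
Reagents that add atoms: none
Why: Titanium-mediated C-3-selective opening of a 2,3-epoxy alcohol: benzoate attacks the chelated epoxide at the secondary carbon C6 by SN2 with inversion and leaves the C1–O bond intact, which sets the trans C1-OH/C6-OBz pair.

Step 5
Reactants: 7 (1S,6R)-6-hydroxy-6-(hydroxymethyl)cyclohex-3-en-1-yl benzoate
Product: 8 [(1R,6S)-6-(benzoyloxy)-1-hydroxycyclohex-3-en-1-yl]methyl benzoate
Conditions: BzCl (1.3 equiv), pyridine, CH2Cl2, 0 °C
Reagents that add atoms: benzoyl chloride, O=C(Cl)c1ccccc1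
Why: Acylation with an acid chloride selects the primary C7 hydroxyl over the tertiary C1 hydroxyl; any benzoate that had shifted from O6 to O7 in step 4 converges on the same dibenzoate because only the tertiary hydroxyl resists acylation.

Step 6
Reactants: 8 [(1R,6S)-6-(benzoyloxy)-1-hydroxycyclohex-3-en-1-yl]methyl benzoate
Product: 9 [(1R,3R,4R,6S)-6-(benzoyloxy)-3,4-dibromo-1-hydroxycyclohexyl]methyl benzoate
Conditions: Br2 (1.05 equiv), CH2Cl2, −78 → −40 °C; Na2S2O3 quench
Reagents that add atoms: bromine, BrBr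
Why: Electrophilic anti addition through the bromonium ion gives the trans-3,4-dibromide; the two new centres are temporary and are erased in the next step.

Step 7
Reactants: 9 [(1R,3R,4R,6S)-6-(benzoyloxy)-3,4-dibromo-1-hydroxycyclohexyl]methyl benzoate
Product: 11 [(1R,6S)-6-(benzoyloxy)-1-hydroxycyclohexa-2,4-dien-1-yl]methyl benzoate, via allylic bromide 10 (not isolated)
Conditions: DBU (4 equiv), THF, rt → 45 °C; neutral work-up, Et3N-washed silica, used at once
Reagents that add atoms: none
Why: Two successive base-induced dehydrobrominations (E2, then E2 of the allylic bromide) place the alkenes at C2=C3 and C4=C5, the standard cyclohexene to cyclohexa-1,3-diene sequence; C1 is quaternary, so aromatisation by simple elimination is blocked and C1/C6 are untouched.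

Step 8
Reactants: 11 [(1R,6S)-6-(benzoyloxy)-1-hydroxycyclohexa-2,4-dien-1-yl]methyl benzoate
Product: 12 [(1R,2S,5R,6S)-6-(benzoyloxy)-2,5-epidioxy-1-hydroxycyclohex-3-en-1-yl]methyl benzoate
Conditions: O2, tetraphenylporphyrin (1 mol%), visible light, CH2Cl2, −20 → 0 °C
Reagents that add atoms: dioxygen (singlet oxygen made by sensitisation), O=O
Why: Sensitised singlet oxygen should add to the ring-held s-cis diene C2=C3–C4=C5 in a concerted suprafacial [4+2] hetero-Diels–Alder reaction that forms the C2–O and C5–O bonds together and moves the alkene to C3=C4. The closest known reactions are the photooxygenations of trans-5,6-diacyloxycyclohexa-1,3-dienes and of arene dihydrodiol derivatives to their endoperoxides. The 1,2-dioxene ring of the 2,3-dioxabicyclo[2.2.2]octene closes by this cycloaddition mode, both oxygen atoms bonding to the same face. The new stereocentres C2 and C5 are both fixed by the face of approach, which is set by C1 and C6: the lower face carries the C6 benzoate and the C7 benzoyloxymethyl arm, the upper face only the C1 hydroxyl and the C6 hydrogen, and in a non-hydrogen-bonding solvent the allylic C1 hydroxyl can also steer the oxidant by hydrogen bonding. The step needs π-facial selectivity and cycloaddition over ene reaction; the first rests on this substituent pattern, the second on the cisoid diene, for which [4+2] addition outruns hydrogen abstraction at C6.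

Step 9
Reactants: 12 [(1R,2S,5R,6S)-6-(benzoyloxy)-2,5-epidioxy-1-hydroxycyclohex-3-en-1-yl]methyl benzoate
Product: 13 [(1S,2S,5R,6S)-6-(benzoyloxy)-1,2,5-trihydroxycyclohex-3-en-1-yl]methyl benzoate
Conditions: Zn dust, AcOH, CH2Cl2, 0 °C → rt
Reagents that add atoms: none
Why: Two-electron reductive cleavage of the O–O bond by zinc/acetic acid breaks no C–O bond, so C2 and C5 keep their configuration and the cis-2,5-diol results.

Step 10
Reactants: 13 [(1S,2S,5R,6S)-6-(benzoyloxy)-1,2,5-trihydroxycyclohex-3-en-1-yl]methyl benzoate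
Product: 14 [(1S,2S,5R,6S)-6-(benzoyloxy)-5-[(tert-butyldimethylsilyl)oxy]-1,2-dihydroxycyclohex-3-en-1-yl]methyl benzoate
Conditions: TBSCl (1.2 equiv), imidazole, DMF, 0 °C
Reagents that add atoms: tert-butyldimethylsilyl chloride, CC(C)(C)[Si](C)(C)Cl
Why: Silyl ether formation is governed by steric access: the C5 hydroxyl, flanked by a CH carbon, should react, while the C2 hydroxyl next to the quaternary C1 and the tertiary C1 hydroxyl are left.

Step 11
Reactants: 14 [(1S,2S,5R,6S)-6-(benzoyloxy)-5-[(tert-butyldimethylsilyl)oxy]-1,2-dihydroxycyclohex-3-en-1-yl]methyl benzoate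
Product: 15 [(1R,5R,6S)-6-(benzoyloxy)-5-[(tert-butyldimethylsilyl)oxy]-1-hydroxy-2-oxocyclohex-3-en-1-yl]methyl benzoate
Conditions: IBX (2 equiv), DMSO, rt
Reagents that add atoms: none
Why: IBX oxidation of the remaining secondary allylic C2 alcohol gives the enone under neutral conditions without cleaving the adjacent tertiary carbinol; only C2 changes and it becomes sp2.

Step 12
Reactants: 15 [(1R,5R,6S)-6-(benzoyloxy)-5-[(tert-butyldimethylsilyl)oxy]-1-hydroxy-2-oxocyclohex-3-en-1-yl]methyl benzoate
Product: 16 [(1R,5R,6S)-6-(benzoyloxy)-1,5-dihydroxy-2-oxocyclohex-3-en-1-yl]methyl benzoate (CNP0212960.1)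
Conditions: HF·pyridine, pyridine, THF, 0 °C → rt
Reagents that add atoms: none
Why: Fluoride-mediated desilylation under buffered, non-basic conditions frees the C5 hydroxyl without benzoate migration or base-induced elimination of the γ-hydroxy enone.

**Compound list**

1 | buta-1,3-diene | C=CC=C | starting material
2 | methyl propiolate | C#CC(=O)OC | starting material
3 | methyl cyclohexa-1,4-diene-1-carboxylate | COC(=O)C1=CCC=CC1 | intermediate
4 | (cyclohexa-1,4-dien-1-yl)methanol | OCC1=CCC=CC1 | intermediate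
5 | [(1R,6R)-7-oxabicyclo[4.1.0]hept-3-en-1-yl]methanol | OC[C@]12CC=CC[C@H]1O2 | intermediate
6 | benzoic acid | OC(=O)c1ccccc1 | starting material
7 | (1S,6R)-6-hydroxy-6-(hydroxymethyl)cyclohex-3-en-1-yl benzoate | OC[C@]1(O)CC=CC[C@@H]1OC(=O)c1ccccc1 | intermediate
8 | [(1R,6S)-6-(benzoyloxy)-1-hydroxycyclohex-3-en-1-yl]methyl benzoate | O=C(OC[C@]1(O)CC=CC[C@@H]1OC(=O)c1ccccc1)c1ccccc1 | intermediate
9 | [(1R,3R,4R,6S)-6-(benzoyloxy)-3,4-dibromo-1-hydroxycyclohexyl]methyl benzoate (trans-3,4-dibromide) | O=C(OC[C@]1(O)C[C@@H](Br)[C@H](Br)C[C@@H]1OC(=O)c1ccccc1)c1ccccc1 | intermediate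
10 | [(1R,3R,6S)-6-(benzoyloxy)-3-bromo-1-hydroxycyclohex-4-en-1-yl]methyl benzoate (allylic bromide, not isolated) | O=C(OC[C@]1(O)C[C@@H](Br)C=C[C@@H]1OC(=O)c1ccccc1)c1ccccc1 | intermediate
11 | [(1R,6S)-6-(benzoyloxy)-1-hydroxycyclohexa-2,4-dien-1-yl]methyl benzoate (C1-OH and C6-OBz trans) | O=C(OC[C@]1(O)C=CC=C[C@@H]1OC(=O)c1ccccc1)c1ccccc1 | intermediate
12 | [(1R,2S,5R,6S)-6-(benzoyloxy)-2,5-epidioxy-1-hydroxycyclohex-3-en-1-yl]methyl benzoate (peroxide bridge on the face of the C1 hydroxyl) | O=C(OC[C@]1(O)[C@@H]2C=C[C@@H](OO2)[C@@H]1OC(=O)c1ccccc1)c1ccccc1 | intermediate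
13 | [(1S,2S,5R,6S)-6-(benzoyloxy)-1,2,5-trihydroxycyclohex-3-en-1-yl]methyl benzoate | O=C(OC[C@]1(O)[C@@H](O)C=C[C@@H](O)[C@@H]1OC(=O)c1ccccc1)c1ccccc1 | intermediate
14 | [(1S,2S,5R,6S)-6-(benzoyloxy)-5-[(tert-butyldimethylsilyl)oxy]-1,2-dihydroxycyclohex-3-en-1-yl]methyl benzoate | O=C(OC[C@]1(O)[C@@H](O)C=C[C@@H](O[Si](C)(C)C(C)(C)C)[C@@H]1OC(=O)c1ccccc1)c1ccccc1 | intermediate
15 | [(1R,5R,6S)-6-(benzoyloxy)-5-[(tert-butyldimethylsilyl)oxy]-1-hydroxy-2-oxocyclohex-3-en-1-yl]methyl benzoate | O=C(OC[C@]1(O)C(=O)C=C[C@@H](O[Si](C)(C)C(C)(C)C)[C@@H]1OC(=O)c1ccccc1)c1ccccc1 | intermediate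
16 | [(1R,5R,6S)-6-(benzoyloxy)-1,5-dihydroxy-2-oxocyclohex-3-en-1-yl]methyl benzoate (CNP0212960.1) | O=C(OC[C@]1(O)C(=O)C=C[C@@H](O)[C@@H]1OC(=O)c1ccccc1)c1ccccc1 | target

**Step count and risks**

Total step count: 12. Longest linear sequence: 12 steps (1/2 → 16).

Steps most likely to fail:

1. Step 8. Oxygen may add in part on the ester-bearing face, or ene oxidation at C6–H may compete, which would give the C2/C5-epimeric peroxide or hydroperoxides. The fallback sets out from 11 and returns at 16. Vanadium-catalysed, hydroxyl-directed epoxidation (VO(acac)2, TBHP, CH2Cl2) of the proximal C2=C3 alkene should give [(1R,2S,3S,6S)-6-(benzoyloxy)-2,3-epoxy-1-hydroxycyclohex-4-en-1-yl]methyl benzoate F1, with the oxygen delivered from the metal bound to the C1 hydroxyl and therefore cis to it. Palladium(0)-catalysed 1,4-addition of acetic acid to this vinyl epoxide (Pd(PPh3)4, AcOH, THF) proceeds with double inversion and should give the cis-5-acetoxy-2-ol [(1S,2S,5R,6S)-5-acetoxy-6-(benzoyloxy)-1,2-dihydroxycyclohex-3-en-1-yl]methyl benzoate F2. IBX oxidation of its C2 hydroxyl gives the acetoxy enone [(1R,5R,6S)-5-acetoxy-6-(benzoyloxy)-1-hydroxy-2-oxocyclohex-3-en-1-yl]methyl benzoate F3. Acid methanolysis (HCl from AcCl in MeOH, 0 °C), which takes acetates before benzoates, then frees the C5 hydroxyl to give 16. This path replaces steps 8–12 and relays the face through a metal-bound oxidant instead of steric approach.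

2. Step 10. Discrimination between the C5 and C2 hydroxyls may be incomplete, giving C2 or double silylation, or imidazole may trigger benzoate migration from O6 to O5. The fallback sets out from 13 and returns at 16 without a protecting group. Dibutyltin oxide (toluene, reflux, water removed) can only form a five-membered stannylene on the cis C1/C2 diol, giving the 1,2-O-dibutylstannylene acetal of triol 13 F4. Oxidation of this acetal with NBS (CHCl3, rt) occurs at the only stannylene carbinol bearing hydrogen, C2, and gives the α-hydroxy enone 16 directly.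

3. Step 7. The double dehydrobromination may stall, divert to a vinyl bromide, or be followed by aromatisation of the sensitive diene under prolonged base treatment. The fallback sets out from 8 and returns at 11. Anti addition of PhSeBr (CH2Cl2, −78 °C) gives [(1R,3R,4R,6S)-6-(benzoyloxy)-3-bromo-1-hydroxy-4-(phenylselanyl)cyclohexyl]methyl benzoate F5 (its regioisomer converges). Oxidation with H2O2/pyridine at 0 °C induces selenoxide syn-elimination away from bromine and gives the allylic bromide 10, which can be isolated. A single mild E2 with DBU (1.5 equiv, rt) then gives 11, so strong-base exposure is cut to one elimination from an activated bromide.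

**Further compounds**

F1 | step 8 | [(1R,2S,3S,6S)-6-(benzoyloxy)-2,3-epoxy-1-hydroxycyclohex-4-en-1-yl]methyl benzoate (epoxide cis to C1-OH) | O=C(OC[C@]1(O)[C@H]2O[C@H]2C=C[C@@H]1OC(=O)c1ccccc1)c1ccccc1
F2 | step 8 | [(1S,2S,5R,6S)-5-acetoxy-6-(benzoyloxy)-1,2-dihydroxycyclohex-3-en-1-yl]methyl benzoate | O=C(OC[C@]1(O)[C@@H](O)C=C[C@@H](OC(C)=O)[C@@H]1OC(=O)c1ccccc1)c1ccccc1
F3 | step 8 | [(1R,5R,6S)-5-acetoxy-6-(benzoyloxy)-1-hydroxy-2-oxocyclohex-3-en-1-yl]methyl benzoate | O=C(OC[C@]1(O)C(=O)C=C[C@@H](OC(C)=O)[C@@H]1OC(=O)c1ccccc1)c1ccccc1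
F4 | step 10 | 1,2-O-dibutylstannylene acetal of triol 13 (Sn bridging O1 and O2) | O=C(OC[C@]1(O[Sn](CCCC)(CCCC)O2)[C@@H]2C=C[C@@H](O)[C@@H]1OC(=O)c1ccccc1)c1ccccc1
F5 | step 7 | [(1R,3R,4R,6S)-6-(benzoyloxy)-3-bromo-1-hydroxy-4-(phenylselanyl)cyclohexyl]methyl benzoate | O=C(OC[C@]1(O)C[C@@H](Br)[C@H]([Se]c2ccccc2)C[C@@H]1OC(=O)c1ccccc1)c1ccccc1
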